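I was asked whether this flask still moved at 40 min. Over the catalyst Zd, Za gives Zb and Zc, and Zb may go on to Ze.

- autumn: Za 0.25 M; Zd 2.5 mM (in portions, 4); Zf 2.3 mM; the very flask that is asked about, followed so far; portions every 12 s
- flask: Za 0.25 M; Zd 2.5 mM (in portions, 4); Zf 2.3 mM; time 40 min; the portions of Zd follow each other after 12 s, the first at the start

autumn run (percent of the Za charged)

| time / min | Zb / % | Zc / % |
|---|---|---|
| 1.50 | 6.3 | 45.6 |
| 4.00 | 8.7 | 42.3 |
| 8.00 | 9.4 | 41.5 |
| 12.0 | 9.0 | 40.8 |

(each reading ± 0.5 percentage points)

* why nothing more happens at 40 min, or that something still does (forward and back rates have come level / it is still moving / no working catalyst is left / all of Za has reacted)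
* amount of Zb at 40 min, in percent of the Za charged
* amount of Zc at 40 min, in percent of the Za charged

- steps that have been proposed: Za + Zd <-> Zb + Zd; Za + Zd <-> Zc + Zd; Zb <-> Ze; Zd + Zf <-> Zg
- the reaction counts as stopped when no species that holds the Za changes by six tenths of a point or more over the second half of the time

I turned the question round: what had to be true for the flask still to move? One sufficient way was that [Zc] still stood at least 0.6 point above its end at half time, 20.0 min; the rule also counted a change of that size in any other species that holds Za. I took the last reading of the autumn run, this same flask, as a provisional end, and measured the excess of [Zc] over it. Its fall on the common logarithm gave the decade time, a relaxation time read from scattered readings: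

decades fallen = lg(4.8 percentage points / 1.5 points) = 0.505

decade time = 2.50 min / 0.505 = 4.95 min

decade time needed = 18.5 min / lg(4.8 points / 0.6 point) = 20.5 min

The needed time was longer than the read one by a factor of 4.14. At half time I reckoned an excess of 8.8 × 10⁻⁴ points. A leak remained possible. But the last sag of [Zc], 0.7 points, lay between two readings that each scatter by 0.5 points, so I read none. I committed to a stop, with [Zb] near 9.20% and [Zc] near 40.8%.

The forecast differed: it is still moving, with 8.4% Zb and 38% Zc, on “a slow leak Zb → Ze draining the whole pool”.

The flask gave forward and back rates have come level, with 9.37% Zb and 40.9% Zc.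

    Za + Zd ⇌ Zb + Zd, rate k1*[Za]*[Zd] forward; the back reaction follows from the equilibrium constant (K = 0.229, k = 3.95 L mol⁻¹ s⁻¹)
    Za + Zd ⇌ Zc + Zd, rate k2*[Za]*[Zd] forward; the back reaction follows from the equilibrium constant (K = 1.00, k = 103 L mol⁻¹ s⁻¹)
    Zb ⇌ Ze (K = 0.940, k = 0.0180 s⁻¹)
    Zd + Zf ⇌ Zg, settled at all times (K = 1570 L mol⁻¹)

Against my 8.8 × 10⁻⁴ points, this flask moved 0 points over the second half. The neighbour flask, left until 1.0 h, ran 4.04 decade times past the asked time and held 9.37% Zb and 40.9% Zc. One reason for the stop was the return of Zb to Za. In the run without that return the flask no longer ended level, and Zb at 40 min went from 9.37% to 51.2%.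

The readings come from a simulation for an exercise, noise included.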